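**Retrosynthetic overview**

- The C1–C10 epoxide is put in last by a Shi epoxidation of the macrocyclic 1(10)Z,4Z-diene.
- The ten-membered ring is closed at C3–C4 by an intramolecular Nozaki–Hiyama–Kishi reaction of a (Z)-alkenyl iodide onto a C3 aldehyde.
- The trans α-methylene-γ-lactone (C6–C7 bond, C6 and C7 stereocentres) comes from a chiral phosphoric acid-catalysed allylboration–lactonisation of a 2-(methoxycarbonyl)allylboronate with (Z)-3-iodobut-2-enal.
- The boronate comes from a γ-acyloxy ynoate: methyl propiolate is added to a C8 aldehyde (the Z-C1=C10 alkene is locked by Birch reduction and ozonolysis of 3-methylanisole), and the alcohol is esterified with epoxyangelic acid made by Shi epoxidation.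
- Order of ring formation: side-chain oxirane (step 2), γ-lactone (step 12), ten-membered carbocycle (step 14), ring oxirane (step 15).

Assumption: germacrane numbering (C1–C15, lactone C12–O–C6) is used for the late intermediates, and compounds 1, 6, 10, 15 and 19 are taken as commercial.

**Route**

Step 1
Reactants: 1 methyl angelate [methyl (2Z)-2-methylbut-2-enoate]
Product: 2 (2Z)-2-methylbut-2-en-1-ol
Conditions: i-Bu2AlH (2.2 equiv), CH2Cl2, −78 → 0 °C
Reagents that add atoms: none
Why: 1,2-Hydride reduction of the enoate gives the allylic alcohol and leaves the Z-trisubstituted alkene untouched.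

Step 2
Reactants: 2 (2Z)-2-methylbut-2-en-1-ol
Product: 3 [(2S,3R)-2,3-dimethyloxiran-2-yl]methanol
Conditions: D-fructose-derived Shi ketone (30 mol %), Oxone (2KHSO5·KHSO4·K2SO4), K2CO3, Bu4NHSO4, aq. Na2B4O7/Na2EDTA, MeCN–DMM, 0 °C
Reagents that add atoms: potassium peroxymonosulfate (KHSO5 of Oxone), [K+].[O-]S(=O)(=O)OO
Why: Shi epoxidation, in which the chiral dioxirane attacks the Z-trisubstituted alkene through the spiro transition state with the vinylic H toward the catalyst ketal, sets the first two stereocentres (2S,3R) by organocatalysis.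

Step 3
Reactants: 3 [(2S,3R)-2,3-dimethyloxiran-2-yl]methanol
Product: 5 (2R,3R)-2,3-dimethyloxirane-2-carboxylic acid, via epoxy aldehyde 4 (not isolated)
Conditions: TEMPO (20 mol %), PhI(OAc)2 (2.2 equiv), MeCN/H2O 1:1, 25 °C
Reagents that add atoms: water, O
Why: Oxoammonium (TEMPO) oxidation takes the primary alcohol through the aldehyde hydrate to the acid without opening the oxirane or touching either stereocentre.

Step 4
Reactants: 6 but-2-yn-1-ol
Product: 8 (2Z)-3-iodobut-2-en-1-ol, via cyclic alkenylaluminate 7 (not isolated)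
Conditions: NaAlH2(OCH2CH2OMe)2, THF, 0 → 25 °C; then I2, −78 → 0 °C
Reagents that add atoms: iodine, II
Why: Alkoxide-directed trans-hydroalumination gives the five-membered oxaaluminacycle, and iodinolysis of its C–Al bond with retention places I cis to CH2OH (Z).

Step 5
Reactants: 8 (2Z)-3-iodobut-2-en-1-ol
Product: 9 (2Z)-3-iodobut-2-enal
Conditions: MnO2 (activated), CH2Cl2, 25 °C, dark
Reagents that add atoms: none
Why: Heterogeneous allylic oxidation with MnO2 gives the enal under neutral conditions that do not isomerise the Z alkene.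

Step 6
Reactants: 10 3-methylanisole
Product: 11 1-methoxy-5-methylcyclohexa-1,4-diene
Conditions: Li, NH3 (l), THF, t-BuOH, −78 → −33 °C
Reagents that add atoms: none
Why: Birch reduction leaves both donor-substituted carbons sp2, so the ring fixes the future C1=C10 alkene in the cis (Z) geometry.

Step 7
Reactants: 11 1-methoxy-5-methylcyclohexa-1,4-diene
Product: 13 methyl (3Z)-6,6-dimethoxy-3-methylhex-3-enoate, via aldehyde ester 12 (not isolated)
Conditions: O3 (1.0 equiv), pyridine, CH2Cl2/MeOH, −78 °C; Me2S; then HC(OMe)3, p-TsOH (cat.), 25 °C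
Reagents that add atoms: ozone, [O-][O+]=O; trimethyl orthoformate, COC(OC)OC
Why: Ozonolysis cleaves the much more electron-rich enol-ether alkene selectively, the ring-derived Z geometry is kept, and the new aldehyde (future C3) is masked in the same pot as its dimethyl acetal.

Step 8
Reactants: 13 methyl (3Z)-6,6-dimethoxy-3-methylhex-3-enoate
Product: 14 (3Z)-6,6-dimethoxy-3-methylhex-3-enal
Conditions: i-Bu2AlH (1.05 equiv), CH2Cl2, −78 °C; used crude
Reagents that add atoms: none
Why: Half-reduction of the ester stops at the aluminium hemiacetal at −78 °C and gives the β,γ-unsaturated aldehyde (C8), which is used at once to avoid conjugation.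

Step 9
Reactants: 14 (3Z)-6,6-dimethoxy-3-methylhex-3-enal; 15 methyl propiolate
Product: 17 methyl (4R,6Z)-4-hydroxy-9,9-dimethoxy-6-methylnon-6-en-2-ynoate, via zinc alkynide 16 (not isolated)
Conditions: Me2Zn (3 equiv), (S,S)-ProPhenol (20 mol %; the enantiomer that gives the 4R carbinol), Ph3PO (40 mol %), toluene, 4 °C
Reagents that add atoms: none
Why: Zinc–ProPhenol-catalysed asymmetric alkynylation delivers the zinc alkynide to one aldehyde face under catalyst control and sets C8 (4R here).

Step 10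
Reactants: 17 methyl (4R,6Z)-4-hydroxy-9,9-dimethoxy-6-methylnon-6-en-2-ynoate; 5 (2R,3R)-2,3-dimethyloxirane-2-carboxylic acid
Product: 18 methyl (4R,6Z)-4-{[(2R,3R)-2,3-dimethyloxirane-2-carbonyl]oxy}-9,9-dimethoxy-6-methylnon-6-en-2-ynoate
Conditions: EDC·HCl, DMAP (cat.), CH2Cl2, 0 → 25 °C
Reagents that add atoms: none
Why: Steglich (carbodiimide) esterification acylates the propargylic alcohol with retention at every centre and blocks O8 so that only O6 can later lactonise.

Step 11
Reactants: 18 (ynoate ester); 19 2-(iodomethyl)-4,4,5,5-tetramethyl-1,3,2-dioxaborolane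
Product: 21 methyl (2Z,4R,6Z)-4-{[(2R,3R)-2,3-dimethyloxirane-2-carbonyl]oxy}-9,9-dimethoxy-6-methyl-2-[(4,4,5,5-tetramethyl-1,3,2-dioxaborolan-2-yl)methyl]nona-2,6-dienoate, via vinylalane 20 (not isolated)
Conditions: i-Bu2AlH (1.2 equiv), HMPA, THF, 0 °C; then 19, 0 → 25 °C
Reagents that add atoms: none
Why: Syn 1,4-hydroalumination of the ynoate (vinylalumination) gives the α-alumino acrylate with C8 cis to CO2Me, and C-alkylation with the iodomethylboronate keeps that geometry; chemoselectivity over the hindered epoxy ester rests on the HMPA-moderated hydride.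

Step 12
Reactants: 21 (allylboronate); 9 (2Z)-3-iodobut-2-enal
Product: 23 (1R,3Z)-1-[(2S,3R)-2-[(1Z)-2-iodoprop-1-en-1-yl]-4-methylidene-5-oxooxolan-3-yl]-6,6-dimethoxy-3-methylhex-3-en-1-yl (2R,3R)-2,3-dimethyloxirane-2-carboxylate, via borate ester 22 (not isolated)
Conditions: (S)-TRIP [(S)-3,3′-bis(2,4,6-triisopropylphenyl)-1,1′-binaphthyl-2,2′-diyl hydrogen phosphate] (10 mol %), 4 Å MS, toluene, 0 → 30 °C; then PPTS (cat.), 40 °C
Reagents that add atoms: none
Why: Proposed new method: a chiral phosphoric acid-catalysed allylboration–lactonisation of an ester-deactivated, γ-substituted 2-(methoxycarbonyl)allyl pinacolboronate, in which P–OH hydrogen-bonds to a pinacol oxygen (raising boron Lewis acidity, as strong achiral acids do for this reagent class) and P=O binds the formyl C–H so that the enal reacts on its Si face through a closed chair with the iodoalkenyl group equatorial; the (2Z)-boronate puts C8 equatorial, which gives the anti adduct (6S,7S in germacrane numbering) and, after acyl transfer of the borate onto the methyl ester, the trans lactone; the A(1,3)-minimised rotamer at C8 (H-8 eclipsing the ester, C9 anti to the incoming aldehyde) is expected to make substrate and catalyst control matched; the closest known reaction types are the chiral phosphoric acid-catalysed allylboration of aldehydes with simple allyl pinacolboronates and the Brønsted or Lewis acid-accelerated lactone-forming additions of achiral 2-(alkoxycarbonyl)allylboronates.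

Step 13
Reactants: 23 (iodoalkenyl lactone acetal)
Product: 24 (1R,3Z)-1-[(2S,3R)-2-[(1Z)-2-iodoprop-1-en-1-yl]-4-methylidene-5-oxooxolan-3-yl]-3-methyl-6-oxohex-3-en-1-yl (2R,3R)-2,3-dimethyloxirane-2-carboxylate
Conditions: LiBF4, MeCN/H2O (98:2), 25 °C; used crude
Reagents that add atoms: water, O
Why: Mild Lewis acid-promoted acetal hydrolysis frees the C3 aldehyde while the glycidic ester, alkenyl iodide and methylene lactone are inert.

Step 14
Reactants: 24 (aldehyde alkenyl iodide)
Product: 26 (3S,6R,7R,8R)-8-{[(2R,3R)-2,3-dimethyloxirane-2-carbonyl]oxy}-3-hydroxygermacra-1(10)Z,4Z,11(13)-trien-12,6-olide, via alkenylchromium 25 (not isolated)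
Conditions: CrCl2 (8 equiv), NiCl2 (2 mol %), chiral oxazoline–sulfonamide ligand (Kishi type, enantiomer chosen in a model coupling), Et3N, THF/MeCN, 25 °C, 2 mM, slow addition
Reagents that add atoms: none
Why: Intramolecular Nozaki–Hiyama–Kishi reaction, in which NiCl2-catalysed formation of the alkenylchromium species keeps the Z geometry and its addition to the aldehyde closes the ten-membered ring; the chiral ligand on chromium together with the macrocyclic transition state sets C3 (S), the least secure centre of the route.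

Step 15
Reactants: 26 (macrocyclic triene lactone)
Product: 27 (1R,3S,6R,7R,8R,10S)-1,10-epoxy-8-{[(2R,3R)-2,3-dimethyloxirane-2-carbonyl]oxy}-3-hydroxygermacra-4Z,11(13)-dien-12,6-olide (target)
Conditions: D-fructose-derived Shi ketone (30 mol %), Oxone (2KHSO5·KHSO4·K2SO4), K2CO3, Bu4NHSO4, aq. Na2B4O7/Na2EDTA, MeCN–DMM, 0 °C
Reagents that add atoms: potassium peroxymonosulfate (KHSO5 of Oxone), [K+].[O-]S(=O)(=O)OO
Why: Shi epoxidation, in which the electrophilic dioxirane picks the only electron-rich alkene (C1=C10) over the oxygen-flanked C4=C5 and the electron-poor methylene lactone and delivers oxygen in the same facial sense as in step 2, gives the (1R,10S) cis-oxirane.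

**Compound list**

1 | methyl angelate, methyl (2Z)-2-methylbut-2-enoate | C/C=C(/C)C(=O)OC | starting material
2 | (2Z)-2-methylbut-2-en-1-ol | C/C=C(/C)CO | intermediate
3 | [(2S,3R)-2,3-dimethyloxiran-2-yl]methanol | OC[C@]1(C)O[C@@H]1C | intermediate
4 | (2R,3R)-2,3-dimethyloxirane-2-carbaldehyde | O=C[C@]1(C)O[C@@H]1C | intermediate (not isolated)
5 | (2R,3R)-2,3-dimethyloxirane-2-carboxylic acid (epoxyangelic acid) | OC(=O)[C@]1(C)O[C@@H]1C | intermediate
6 | but-2-yn-1-ol | CC#CCO | starting material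
7 | sodium 2,2-bis(2-methoxyethoxy)-3-methyl-2,5-dihydro-1,2-oxaluminol-2-uide (cyclic alkenylaluminate) | [Na+].CC1=CCO[Al-]1(OCCOC)OCCOC | intermediate (not isolated)
8 | (2Z)-3-iodobut-2-en-1-ol | C/C(I)=C/CO | intermediate
9 | (2Z)-3-iodobut-2-enal | C/C(I)=C/C=O | intermediate
10 | 3-methylanisole | COc1cccc(C)c1 | starting material
11 | 1-methoxy-5-methylcyclohexa-1,4-diene | COC1=CCC=C(C)C1 | intermediate
12 | methyl (3Z)-3-methyl-6-oxohex-3-enoate | COC(=O)C/C(C)=C\CC=O | intermediate (not isolated)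
13 | methyl (3Z)-6,6-dimethoxy-3-methylhex-3-enoate | COC(=O)C/C(C)=C\CC(OC)OC | intermediate
14 | (3Z)-6,6-dimethoxy-3-methylhex-3-enal | O=CC/C(C)=C\CC(OC)OC | intermediate
15 | methyl propiolate | C#CC(=O)OC | starting material
16 | methyl 3-(methylzincio)prop-2-ynoate | C[Zn]C#CC(=O)OC | intermediate (not isolated)
17 | methyl (4R,6Z)-4-hydroxy-9,9-dimethoxy-6-methylnon-6-en-2-ynoate | COC(=O)C#C[C@H](O)C/C(C)=C\CC(OC)OC | intermediate
18 | methyl (4R,6Z)-4-{[(2R,3R)-2,3-dimethyloxirane-2-carbonyl]oxy}-9,9-dimethoxy-6-methylnon-6-en-2-ynoate | COC(=O)C#C[C@H](OC(=O)[C@]1(C)O[C@@H]1C)C/C(C)=C\CC(OC)OC | intermediate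
19 | 2-(iodomethyl)-4,4,5,5-tetramethyl-1,3,2-dioxaborolane | ICB1OC(C)(C)C(C)(C)O1 | starting material
20 | methyl (2E,4R,6Z)-2-[bis(2-methylpropyl)alumanyl]-4-{[(2R,3R)-2,3-dimethyloxirane-2-carbonyl]oxy}-9,9-dimethoxy-6-methylnona-2,6-dienoate | COC(=O)/C([Al](CC(C)C)CC(C)C)=C\[C@H](OC(=O)[C@]1(C)O[C@@H]1C)C/C(C)=C\CC(OC)OC | intermediate (not isolated)
21 | methyl (2Z,4R,6Z)-4-{[(2R,3R)-2,3-dimethyloxirane-2-carbonyl]oxy}-9,9-dimethoxy-6-methyl-2-[(4,4,5,5-tetramethyl-1,3,2-dioxaborolan-2-yl)methyl]nona-2,6-dienoate | COC(=O)/C(CB1OC(C)(C)C(C)(C)O1)=C\[C@H](OC(=O)[C@]2(C)O[C@@H]2C)C/C(C)=C\CC(OC)OC | intermediate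
22 | methyl (3S,4S,5Z)-3-[(1R,3Z)-1-{[(2R,3R)-2,3-dimethyloxirane-2-carbonyl]oxy}-6,6-dimethoxy-3-methylhex-3-en-1-yl]-6-iodo-2-methylidene-4-[(4,4,5,5-tetramethyl-1,3,2-dioxaborolan-2-yl)oxy]hept-5-enoate | C=C(C(=O)OC)[C@@H]([C@H](OB1OC(C)(C)C(C)(C)O1)/C=C(/C)I)[C@H](OC(=O)[C@]2(C)O[C@@H]2C)C/C(C)=C\CC(OC)OC | intermediate (not isolated)
23 | (1R,3Z)-1-[(2S,3R)-2-[(1Z)-2-iodoprop-1-en-1-yl]-4-methylidene-5-oxooxolan-3-yl]-6,6-dimethoxy-3-methylhex-3-en-1-yl (2R,3R)-2,3-dimethyloxirane-2-carboxylate (trans lactone; the oxolane C2 is spatially the target C6, labelled S only because iodine raises the alkenyl priority) | C=C1C(=O)O[C@H](/C=C(/C)I)[C@H]1[C@H](OC(=O)[C@]2(C)O[C@@H]2C)C/C(C)=C\CC(OC)OC | intermediate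
24 | (1R,3Z)-1-[(2S,3R)-2-[(1Z)-2-iodoprop-1-en-1-yl]-4-methylidene-5-oxooxolan-3-yl]-3-methyl-6-oxohex-3-en-1-yl (2R,3R)-2,3-dimethyloxirane-2-carboxylate | C=C1C(=O)O[C@H](/C=C(/C)I)[C@H]1[C@H](OC(=O)[C@]2(C)O[C@@H]2C)C/C(C)=C\CC=O | intermediate
25 | alkenylchromium dichloride of 24 (CrCl2 in place of I, same configuration; chiral ligand on Cr not drawn) | C=C1C(=O)O[C@H](/C=C(/C)[Cr](Cl)Cl)[C@H]1[C@H](OC(=O)[C@]2(C)O[C@@H]2C)C/C(C)=C\CC=O | intermediate (not isolated)
26 | (3S,6R,7R,8R)-8-{[(2R,3R)-2,3-dimethyloxirane-2-carbonyl]oxy}-3-hydroxygermacra-1(10)Z,4Z,11(13)-trien-12,6-olide | C=C1C(=O)O[C@@H]2/C=C(/C)[C@@H](O)C/C=C(C)\C[C@@H](OC(=O)[C@]3(C)O[C@@H]3C)[C@@H]12 | intermediate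
27 | (1R,3S,6R,7R,8R,10S)-1,10-epoxy-8-{[(2R,3R)-2,3-dimethyloxirane-2-carbonyl]oxy}-3-hydroxygermacra-4Z,11(13)-dien-12,6-olide (CNP0268255.3) | C=C1C(=O)O[C@@H]2/C=C(/C)[C@@H](O)C[C@H]3O[C@@]3(C)C[C@@H](OC(=O)[C@]3(C)O[C@@H]3C)[C@@H]12 | target

**Step count and risks**

Total step count: 15 (steps 1–3 side chain, steps 4–5 iodo-enal, steps 6–15 main chain). Longest linear sequence: 10 steps (steps 6–15, from 3-methylanisole).

Step 12 (the proposed new allylboration–lactonisation) may fail because the chiral acid does not turn over with the ester-deactivated boronate, or because catalyst and the C8 stereocentre are mismatched.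

Step 14 (Nozaki–Hiyama–Kishi macrocyclisation) is the step where C3 is least securely controlled; the ring may close with the wrong C3 configuration or as a mixture. The fallback moves stereocontrol from C–C bond formation to a reagent-controlled ketone reduction; it sets out from 24 and comes back at 26. The epimeric ring-closure product, (3R,6R,7R,8R)-8-{[(2R,3R)-2,3-dimethyloxirane-2-carbonyl]oxy}-3-hydroxygermacra-1(10)Z,4Z,11(13)-trien-12,6-olide F1 (alone or mixed with 26), is oxidised with Dess–Martin periodinane to (6R,7R,8R)-8-{[(2R,3R)-2,3-dimethyloxirane-2-carbonyl]oxy}-3-oxogermacra-1(10)Z,4Z,11(13)-trien-12,6-olide F2. Corey–Bakshi–Shibata reduction of F2 ((R)-Me-CBS, catecholborane, toluene, −78 °C; alkenyl group as the large substituent) gives 26.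

Step 15 (late Shi epoxidation) may fail if the dioxirane cannot override the facial bias of the ten-membered ring and gives the (1S,10R) oxirane. The fallback delivers the oxygen in two steps with the opposite facial sense; it sets out from 26 and comes back at 27. NBS in aqueous THF (0 °C) attacks the same exposed face, and water opens the bromonium ion at the tertiary C10 from the other side to give (1S,3S,6R,7R,8R,10S)-1-bromo-8-{[(2R,3R)-2,3-dimethyloxirane-2-carbonyl]oxy}-3,10-dihydroxygermacra-4Z,11(13)-dien-12,6-olide F3. K2CO3 (MeCN, 25 °C) closes the oxirane by intramolecular SN2 at C1 with inversion to give 27.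

**Further compounds**

F1 | step 14 | (3R,6R,7R,8R)-8-{[(2R,3R)-2,3-dimethyloxirane-2-carbonyl]oxy}-3-hydroxygermacra-1(10)Z,4Z,11(13)-trien-12,6-olide | C=C1C(=O)O[C@@H]2/C=C(/C)[C@H](O)C/C=C(C)\C[C@@H](OC(=O)[C@]3(C)O[C@@H]3C)[C@@H]12
F2 | step 14 | (6R,7R,8R)-8-{[(2R,3R)-2,3-dimethyloxirane-2-carbonyl]oxy}-3-oxogermacra-1(10)Z,4Z,11(13)-trien-12,6-olide | C=C1C(=O)O[C@@H]2/C=C(/C)C(=O)C/C=C(C)\C[C@@H](OC(=O)[C@]3(C)O[C@@H]3C)[C@@H]12
F3 | step 15 | (1S,3S,6R,7R,8R,10S)-1-bromo-8-{[(2R,3R)-2,3-dimethyloxirane-2-carbonyl]oxy}-3,10-dihydroxygermacra-4Z,11(13)-dien-12,6-olide | C=C1C(=O)O[C@@H]2/C=C(/C)[C@@H](O)C[C@H](Br)[C@@](C)(O)C[C@@H](OC(=O)[C@]3(C)O[C@@H]3C)[C@@H]12
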